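## The problem

The target is an isoflavone: a benzopyran-4-one (ring A fused to the pyranone ring C) with a 2,4-dihydroxyphenyl ring B at C3, hydroxyls at C5 and C7, and a 2-methylbut-3-en-2-yl (1,1-dimethylallyl) group at C8. There is no stereocentre, so the difficulties are regiochemical. The tertiary allyl group must go to C8 and not to the equally activated C6, and four phenols have to be told apart. The C8 substituent is attached through a quaternary carbon, which excludes ordinary prenylation (it gives the linear isomer) and points to an allyl shift from O7 with inversion. The terminal alkene next to the free 7-hydroxyl cyclises under acid and is saturated by hydrogen, so acidic and hydrogenolytic deprotections must be finished before it exists. C2 of the pyranone is opened by hydroxide, alkoxides and secondary amines, and the resorcinol ring B is a poor aryl-metal partner because it loses the metal easily. The enabling feature is the substitution of ring B: C1' is bonded to C3 and flanked by the C2' hydroxyl, and the C4' oxygen lies 1,3 to that hydroxyl. This is the pattern formed when a vinylketene (C1', C6', C5', C2') takes up an oxygenated alkyne (C3', C4'), so C1' can start as the formyl carbon of a chromone-3-carbaldehyde. Ring A is a phloroglucinol pattern that can be bought complete.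

## Retrosynthesis

**24 from 23.** Only the O–Si bond at the 4'-oxygen is cut. A triisopropylsilyl ether is chosen because the ring-forming step delivers this oxygen already silylated and because fluoride removes it without touching the alkene, the chelated 5-hydroxyl or the pyranone. An alkyl or acetal group here would need acid at the end, which the 1,1-dimethylallyl phenol does not tolerate. 23 differs from 24 by one silyl group, and the forward step only has to be buffered.

**23 from 21.** The bond between C8 and the tertiary allylic carbon is cut, and the five-carbon unit is moved back to O7 as a prenyl ether. Electrophilic prenylation of the free ring A would give the linear isomer and mixtures at C6, C8 and oxygen, and coupling a tertiary allyl unit to C8 has no reliable form. The [3,3] shift through dienone 22 inverts the allyl group, so the tertiary attachment follows automatically, and the ether oxygen limits delivery to C6 or C8. 21 lacks the quaternary carbon. The forward reaction must favour C8 and must run cool enough that the new 7-hydroxyl does not add to the alkene.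

**21 from 19 and 20; 19 from 18.** The O7–C bond is cut to triol 19 and prenyl bromide 20, and the ring A phenols of 19 are traced to dibenzyl ether 18. The order is fixed by the alkene: benzyl ethers leave by hydrogenolysis, so this must precede the arrival of 20. In 19 the 7-hydroxyl is the most acidic (vinylogous to the C4 carbonyl), the 5-hydroxyl is locked in a hydrogen bond, and the 2'-hydroxyl is an ordinary hindered phenol. The alkylation relies on this ranking.

**18 from 8 and 13.** Four bonds of ring B are cut: C1'–C2', C2'–C3', C4'–C5' and C5'–C6'. The neighbouring cut at C3–C1' would need a 2,4-dioxygenated aryl-metal reagent and would bring in ring B with two oxygens still to be differentiated. The present cut leaves diazo ketone 8, which holds no part of ring B beyond a three-carbon chain on the chromone, and alkyne 13, which supplies C3', C4' and the 4'-oxygen. In the forward direction 8 gives vinylketene 14, then cyclobutenone 15, dienylketene 16 and dienone 17. The polarity of ketene and ynol ether must put the hydroxyl at C2' and the silyloxy group at C4'.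

**13 from 9, 10 and 11.** The O–Si bond and the C≡C bond are cut. Lithium ethynolate 12 is the ynolate expected when ethyl formate 9 is homologated with dibromomethane 10, and chlorotriisopropylsilane 11 caps its oxygen. The bulky silyl group favours O- over C-silylation and gives an ynol ether that survives 80 °C.

**8 from 6; 6 from 4 and 5.** The diazo group is traced to the methyl group of enone 6 by diazo transfer through the trifluoroacetyl derivative 7. Acylating a diazoalkane with the unsaturated acid chloride is set aside because diazoalkanes add as dipoles to conjugated alkenes, and there are two here (the enone and the C2=C3 bond of the chromone). The C=C bond of 6 is cut to aldehyde 4 and the acetyl-stabilised ylide 5. A Wittig reaction is preferred to an aldol condensation because the pyranone does not survive hydroxide or amine bases.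

**4 from 3; 3 from 1 and 2.** C2 and the formyl carbon of 4 are removed together. Both come from the formamide reagent of a Vilsmeier–Haack reaction on 2-hydroxyacetophenone 3, which also closes ring C at O1–C2. 3 is phloroacetophenone 1 benzylated twice with benzyl bromide 2. The mirror symmetry of 1 makes its two ortho hydroxyls equivalent, and the one left free is the chelated one needed for ring closure.

## Roads not taken

Alternative 1: The pyranone is closed last, at O1–C8a. The enolate oxygen of hydroxymethylene ketone A2, whose aroyl ring carries fluorine at all three activated positions, displaces an ortho fluoride under a carbonate base (intramolecular SNAr) and gives difluoroisoflavone A1.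
- Merits: the closure is dependable, needs no light and no diazo compound, and ring B enters with its 2',4'-pattern already fixed. To the isoflavone core this road is probably shorter than the chosen one.
- Weak points: the two C–F bonds left in A1 must still become the C5 hydroxyl and the C7 oxygen. That calls for alkoxide nucleophiles on a pyranone whose C2 is itself an acceptor, and the C7 fluoride (para to the ketone) must be distinguished from the C5 fluoride (ortho to it). The acetal groups on ring B then need acid, so they would have to come off before the Claisen step, leaving ring B unprotected during alkylation.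
- Comparison: the chosen plan cannot match the brevity to the core. It sets against it that both ring A oxygens are in place from compound 1, so nothing is substituted on the finished heterocycle, and that the 4'-oxygen of 18 emerges as a fluoride-labile silyl ether.

Alternative 2: The C2=C3 bond is cut. Ylide A4, in which the neighbouring phenol oxygen carries a formyl group, closes by intramolecular Wittig reaction on the formate carbonyl and loses phosphine oxide to give isoflavone A3.
- Merits: the closure is neutral. A3 has both ring B oxygens silylated, so after debenzylation only O5 and O7 would be free. This is a cleaner substrate for the 7-O-prenylation than triol 19, where a free 2'-hydroxyl is present, and in this respect the alternative is better.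
- Weak points: A4 needs a deoxybenzoin whose α-carbon, flanked by a doubly ortho-substituted aroyl group and an electron-rich aryl ring, must be brominated (ring bromination competes) and then quaternised by a phosphine at a hindered secondary centre. The aryl formate must be placed on a chelated phenol and survive ylide generation. The ylide is stabilised by both ketone and aryl ring and has to attack an ester carbonyl, the least willing Wittig acceptor.
- Comparison: the chosen plan sets a shorter, regiospecific construction of ring B against the better protecting-group pattern. It handles the free 2'-hydroxyl through the acidity gap and, if that fails, through one extra silylation.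

Alternative 3: Ring A is grown instead of ring B. Diazo ketone A6, a 4-pyranone that already bears ring B and carries the 1,1-dimethylallyl group on the diazo carbon, would be irradiated with alkyne 13. Wolff shift (C8–C8a), ketene–alkyne addition (C5–C6, C7–C8) and electrocyclisation (C4a–C5) would give A5.
- Merits: the 1,1-dimethylallyl group is placed at C8 by construction, so neither a Claisen step nor the C6/C8 question arises. No benzyl ethers and no hydrogenolysis are needed, and one global desilylation would finish the synthesis. On regiocontrol and endgame length this road is better than the chosen one.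
- Weak points: A6 has a tertiary alkyl group on the diazo carbon and is hard to make, since diazo transfer to so hindered a position is unfavourable. The resulting ketene is disubstituted and bulky, so alkyne addition and ring opening of a cyclobutenone with a quaternary carbon would be slow. Shifts of the allylic substituents compete with the Wolff shift of an electron-poor pyranonyl carbon. Ring B must be attached to the pyranone beforehand, which brings back the coupling of an ortho-oxygenated resorcinol partner.
- Comparison: the chosen plan pays with the Claisen regiochemistry and a longer endgame. In return it uses a monosubstituted, unhindered ketene of the kind for which this benzannulation is documented, and a precursor (8) reached in four steps from 1.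

Key step: step 6

Remark on the chemistry: (triisopropylsilyloxy)acetylene 13 is not assumed to be a catalogue chemical and is prepared in step 5; compounds 1, 2, 5, 9, 10, 11 and 20 are taken as commercial.

## Route

Step 1
Reactants: 1 1-(2,4,6-trihydroxyphenyl)ethan-1-one (phloroacetophenone); 2 benzyl bromide
Product: 3 1-[2,4-bis(benzyloxy)-6-hydroxyphenyl]ethan-1-one
Conditions: 2 (2.1 equiv), K2CO3, DMF, 0 °C to rt
Reagents that add atoms: none
Why: Williamson etherification; the hydroxyl hydrogen-bonded to the acetyl carbonyl is the least acidic and least nucleophilic, so two equivalents of 2 should leave it free, and the symmetry of 1 makes the two ortho positions equivalent.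

Step 2
Reactants: 3 1-[2,4-bis(benzyloxy)-6-hydroxyphenyl]ethan-1-one
Product: 4 5,7-bis(benzyloxy)-4-oxo-4H-chromene-3-carbaldehyde
Conditions: POCl3, DMF, 0 to 50 °C; then ice-water
Reagents that add atoms: N,N-dimethylformamide CN(C)C=O; water O
Why: Vilsmeier–Haack double formylation of the acetyl methyl group; the phenol oxygen closes onto one iminium carbon with loss of dimethylamine and hydrolysis of the other gives the aldehyde, the standard route from 2-hydroxyacetophenones to chromone-3-carbaldehydes.

Step 3
Reactants: 4 5,7-bis(benzyloxy)-4-oxo-4H-chromene-3-carbaldehyde; 5 1-(triphenyl-λ5-phosphanylidene)propan-2-one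
Product: 6 (E)-4-[5,7-bis(benzyloxy)-4-oxo-4H-chromen-3-yl]but-3-en-2-one
Conditions: 5 (1.2 equiv), toluene, 60 °C
Reagents that add atoms: none
Why: Wittig olefination with a ketone-stabilised ylide, which should give the E-enone; the neutral conditions spare the base-sensitive pyranone.

Step 4
Reactants: 6 (E)-4-[5,7-bis(benzyloxy)-4-oxo-4H-chromen-3-yl]but-3-en-2-one
Product: 8 (E)-4-[5,7-bis(benzyloxy)-4-oxo-4H-chromen-3-yl]-1-diazobut-3-en-2-one, via trifluoroacetyl diketone 7 (not isolated)
Conditions: LiN(SiMe3)2, THF, −78 °C; CF3CO2CH2CF3; aq. HCl work-up; then 4-AcNHC6H4SO2N3, Et3N, H2O, MeCN, rt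
Reagents that add atoms: 4-acetamidobenzenesulfonyl azide CC(=O)Nc1ccc(cc1)S(=O)(=O)N=[N+]=[N-]
Why: Detrifluoroacetylative diazo transfer; the kinetic enolate of the methyl group (the only enolisable site) is acylated to 7, which is taken on crude and exchanges its trifluoroacetyl group for the diazo group. The E-alkene keeps the enolate carbon away from C2 of the pyranone, and no diazoalkane that could add to the conjugated alkenes is used.

Step 5
Reactants: 9 ethyl formate; 10 dibromomethane; 11 chlorotriisopropylsilane
Product: 13 (triisopropylsilyloxy)acetylene, via lithium ethynolate 12 (not isolated)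
Conditions: lithium 2,2,6,6-tetramethylpiperidide, THF, −78 °C; then n-BuLi, −78 °C to rt; then 11, −78 °C to rt; distillation
Reagents that add atoms: none
Why: Kowalski ester homologation stopped at the ynolate; dibromomethyllithium adds to 9, bromine–lithium exchange and loss of ethoxide followed by a second metalation give a carbenoid that rearranges to 12. The bulky silyl chloride should silylate 12 on oxygen, as it does with other ester-derived ynolates.

Step 6
Reactants: 8 (E)-4-[5,7-bis(benzyloxy)-4-oxo-4H-chromen-3-yl]-1-diazobut-3-en-2-one; 13 (triisopropylsilyloxy)acetylene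
Product: 18 5,7-bis(benzyloxy)-3-[2-hydroxy-4-(triisopropylsilyloxy)phenyl]-4H-chromen-4-one, via vinylketene 14 (not isolated), via vinylcyclobutenone 15 (not isolated), via dienylketene 16 (not isolated), via cyclohexadienone 17 (not isolated)
Conditions: 13 (2 equiv), hν (420 nm LED), degassed ClCH2CH2Cl (0.05 M), rt; then 80 °C in the dark
Reagents that add atoms: none
Why: Irradiation in the long-wavelength diazo band, beyond the main chromone absorption, should expel N2 and shift the alkenyl group from the carbonyl carbon to the diazo carbon (Wolff rearrangement, C5'–C6') to give vinylketene 14. The ketene carbonyl carbon is attacked by the nucleophilic CH carbon of the silyl ynol ether and the adduct closes to cyclobutenone 15 (formal [2+2], C2'–C3' and C4'–C5'), the only orientation the polarity of the two partners allows. At 80 °C 15 should open by four-electron conrotatory ring opening to dienylketene 16, which closes ring B by six-electron disrotatory electrocyclisation of the ketene carbon onto the alkene carbon bearing the chromone (C1'–C2'); dienone 17 then enolises to the phenol. The closest known reaction type is the Danheiser benzannulation of α,β-unsaturated diazo ketones with trialkylsilyloxyalkynes, which gives resorcinol monosilyl ethers. No stereocentre survives: the racemic centres of 15 and 17 are lost on aromatisation, and E/Z scrambling of the chromone-bearing double bond would not change the product. The selectivity needed is regiochemical, and the substrate secures it: the ketene carbonyl carbon becomes C2' with its hydroxyl next to C1', and the silyloxy carbon ends up meta to it at C4'. Irradiating at room temperature and heating only afterwards separates ketene formation from phenol formation, so the product phenol should not be acylated by the ketene.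

Step 7
Reactants: 18 5,7-bis(benzyloxy)-3-[2-hydroxy-4-(triisopropylsilyloxy)phenyl]-4H-chromen-4-one
Product: 19 5,7-dihydroxy-3-[2-hydroxy-4-(triisopropylsilyloxy)phenyl]-4H-chromen-4-one
Conditions: H2 (1 atm), 10% Pd/C, EtOAc–THF, rt
Reagents that add atoms: none
Why: Hydrogenolysis of the two aryl benzyl ethers; the aprotic solvent keeps the aryl silyl ether, and stopping after two equivalents of hydrogen should avoid saturation of the C2=C3 bond. The step is placed here because no alkene is yet present.

Step 8
Reactants: 19 5,7-dihydroxy-3-[2-hydroxy-4-(triisopropylsilyloxy)phenyl]-4H-chromen-4-one; 20 1-bromo-3-methylbut-2-ene (prenyl bromide)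
Product: 21 5-hydroxy-3-[2-hydroxy-4-(triisopropylsilyloxy)phenyl]-7-[(3-methylbut-2-en-1-yl)oxy]-4H-chromen-4-one
Conditions: 20 (1.1 equiv), K2CO3 (1.05 equiv), acetone, rt to 40 °C
Reagents that add atoms: none
Why: Williamson etherification under limiting mild base; the 7-hydroxyl is vinylogous to the C4 carbonyl and much the most acidic, the 5-hydroxyl is chelated, and the 2'-hydroxyl is a less acidic, hindered phenol, so alkylation should occur at O7.

Step 9
Reactants: 21 5-hydroxy-3-[2-hydroxy-4-(triisopropylsilyloxy)phenyl]-7-[(3-methylbut-2-en-1-yl)oxy]-4H-chromen-4-one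
Product: 23 5,7-dihydroxy-3-[2-hydroxy-4-(triisopropylsilyloxy)phenyl]-8-(2-methylbut-3-en-2-yl)-4H-chromen-4-one, via dienone 22 (not isolated)
Conditions: Eu(fod)3 (fod = 6,6,7,7,8,8,8-heptafluoro-2,2-dimethyloctane-3,5-dionate; 10 mol %), CHCl3, 60 °C
Reagents that add atoms: none
Why: Lanthanide-catalysed aromatic Claisen rearrangement; the [3,3] shift inverts the allyl group, so the tertiary carbon bonds to the ring, and dienone 22 enolises. C8 is expected to be favoured because the ring oxygen and carbonyl of a benzopyranone give the C7–C8 bond more double-bond character, as in the C8 rearrangement of 7-allyloxy chromones and flavones; the low temperature should prevent cyclisation of the product and loss of the prenyl group.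

Step 10
Reactants: 23 5,7-dihydroxy-3-[2-hydroxy-4-(triisopropylsilyloxy)phenyl]-8-(2-methylbut-3-en-2-yl)-4H-chromen-4-one
Product: 24 5,7-dihydroxy-3-(2,4-dihydroxyphenyl)-8-(2-methylbut-3-en-2-yl)-4H-chromen-4-one
Conditions: Bu4NF, AcOH, THF, 0 °C
Reagents that add atoms: none
Why: Fluoride cleavage of the aryl silyl ether; acetic acid buffers the phenoxides, and neither the terminal alkene nor the pyranone reacts with fluoride.

## Compound list

1 | 1-(2,4,6-trihydroxyphenyl)ethan-1-one | CC(=O)c1c(O)cc(O)cc1O | starting material
2 | benzyl bromide | BrCc1ccccc1 | starting material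
3 | 1-[2,4-bis(benzyloxy)-6-hydroxyphenyl]ethan-1-one | CC(=O)c1c(O)cc(OCc2ccccc2)cc1OCc1ccccc1 | intermediate
4 | 5,7-bis(benzyloxy)-4-oxo-4H-chromene-3-carbaldehyde | O=Cc1coc2cc(OCc3ccccc3)cc(OCc3ccccc3)c2c1=O | intermediate
5 | 1-(triphenyl-λ5-phosphanylidene)propan-2-one | CC(=O)C=P(c1ccccc1)(c1ccccc1)c1ccccc1 | starting material
6 | (E)-4-[5,7-bis(benzyloxy)-4-oxo-4H-chromen-3-yl]but-3-en-2-one | CC(=O)/C=C/c1coc2cc(OCc3ccccc3)cc(OCc3ccccc3)c2c1=O | intermediate
7 | (E)-6-[5,7-bis(benzyloxy)-4-oxo-4H-chromen-3-yl]-1,1,1-trifluorohex-5-ene-2,4-dione | O=C(CC(=O)C(F)(F)F)/C=C/c1coc2cc(OCc3ccccc3)cc(OCc3ccccc3)c2c1=O | intermediate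
8 | (E)-4-[5,7-bis(benzyloxy)-4-oxo-4H-chromen-3-yl]-1-diazobut-3-en-2-one | [N-]=[N+]=CC(=O)/C=C/c1coc2cc(OCc3ccccc3)cc(OCc3ccccc3)c2c1=O | intermediate
9 | ethyl formate | CCOC=O | starting material
10 | dibromomethane | BrCBr | starting material
11 | chlorotriisopropylsilane | CC(C)[Si](Cl)(C(C)C)C(C)C | starting material
12 | lithium ethynolate | [Li+].[O-]C#C | intermediate
13 | (triisopropylsilyloxy)acetylene | C#CO[Si](C(C)C)(C(C)C)C(C)C | intermediate
14 | (E)-4-[5,7-bis(benzyloxy)-4-oxo-4H-chromen-3-yl]buta-1,3-dien-1-one | O=C=C/C=C/c1coc2cc(OCc3ccccc3)cc(OCc3ccccc3)c2c1=O | intermediate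
15 | 4-{(E)-2-[5,7-bis(benzyloxy)-4-oxo-4H-chromen-3-yl]ethenyl}-3-(triisopropylsilyloxy)cyclobut-2-en-1-one (racemic) | O=C1C=C(O[Si](C(C)C)(C(C)C)C(C)C)C1/C=C/c1coc2cc(OCc3ccccc3)cc(OCc3ccccc3)c2c1=O | intermediate
16 | (3E,5E)-6-[5,7-bis(benzyloxy)-4-oxo-4H-chromen-3-yl]-3-(triisopropylsilyloxy)hexa-1,3,5-trien-1-one | O=C=C/C(O[Si](C(C)C)(C(C)C)C(C)C)=C\C=C\c1coc2cc(OCc3ccccc3)cc(OCc3ccccc3)c2c1=O | intermediate
17 | 6-[5,7-bis(benzyloxy)-4-oxo-4H-chromen-3-yl]-3-(triisopropylsilyloxy)cyclohexa-2,4-dien-1-one (racemic) | O=C1C=C(O[Si](C(C)C)(C(C)C)C(C)C)C=CC1c1coc2cc(OCc3ccccc3)cc(OCc3ccccc3)c2c1=O | intermediate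
18 | 5,7-bis(benzyloxy)-3-[2-hydroxy-4-(triisopropylsilyloxy)phenyl]-4H-chromen-4-one | O=c1c(-c2ccc(O[Si](C(C)C)(C(C)C)C(C)C)cc2O)coc2cc(OCc3ccccc3)cc(OCc3ccccc3)c12 | intermediate
19 | 5,7-dihydroxy-3-[2-hydroxy-4-(triisopropylsilyloxy)phenyl]-4H-chromen-4-one | O=c1c(-c2ccc(O[Si](C(C)C)(C(C)C)C(C)C)cc2O)coc2cc(O)cc(O)c12 | intermediate
20 | 1-bromo-3-methylbut-2-ene | CC(C)=CCBr | starting material
21 | 5-hydroxy-3-[2-hydroxy-4-(triisopropylsilyloxy)phenyl]-7-[(3-methylbut-2-en-1-yl)oxy]-4H-chromen-4-one | CC(C)=CCOc1cc(O)c2c(=O)c(-c3ccc(O[Si](C(C)C)(C(C)C)C(C)C)cc3O)coc2c1 | intermediate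
22 | 5-hydroxy-3-[2-hydroxy-4-(triisopropylsilyloxy)phenyl]-8-(2-methylbut-3-en-2-yl)-8H-chromene-4,7-dione (racemic) | C=CC(C)(C)C1C(=O)C=C(O)C2=C1OC=C(c1ccc(O[Si](C(C)C)(C(C)C)C(C)C)cc1O)C2=O | intermediate
23 | 5,7-dihydroxy-3-[2-hydroxy-4-(triisopropylsilyloxy)phenyl]-8-(2-methylbut-3-en-2-yl)-4H-chromen-4-one | C=CC(C)(C)c1c(O)cc(O)c2c(=O)c(-c3ccc(O[Si](C(C)C)(C(C)C)C(C)C)cc3O)coc12 | intermediate
24 | 5,7-dihydroxy-3-(2,4-dihydroxyphenyl)-8-(2-methylbut-3-en-2-yl)-4H-chromen-4-one | C=CC(C)(C)c1c(O)cc(O)c2c(=O)c(-c3ccc(O)cc3O)coc12 | target

## Step count and weak points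

Total: 10 steps. Longest linear sequence: 9 steps (steps 1–4 and 6–10); step 5 is a one-step side branch.

**Step 6 (key step).** The most likely failure is diversion of the excited state: the chromone–enone chromophore may absorb competitively and dimerise by [2+2] photoaddition, or the Wolff shift may be slow, so that the ketene is lost to dimerisation or adventitious water before it meets the alkyne. The fallback makes the same ketene without light. It sets out from aldehyde 4: Wittig reaction with the ylide from (2-carboxyethyl)triphenylphosphonium bromide would give (E)-4-[5,7-bis(benzyloxy)-4-oxo-4H-chromen-3-yl]but-3-enoic acid F1, and oxalyl chloride would convert it into (E)-4-[5,7-bis(benzyloxy)-4-oxo-4H-chromen-3-yl]but-3-enoyl chloride F2. Slow addition of Et3N to F2 in the presence of 13 should generate 14 by dehydrochlorination; 14 should be trapped as 15, and heating then returns the route at 18.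

**Step 5.** The formate adduct may collapse to the aldehyde level and add a second carbenoid, the hydrogen shift that must replace the usual carbon shift may be incomplete, and excess butyllithium may metalate the ynolate and lead to C-silylation. The fallback gives up the silyl ynol ether and uses commercial ethoxyacetylene. It sets out from 8, which under the conditions of step 6 should give 5,7-bis(benzyloxy)-3-(4-ethoxy-2-hydroxyphenyl)-4H-chromen-4-one F3. BBr3 would remove the ethyl and both benzyl groups to give 5,7-dihydroxy-3-(2,4-dihydroxyphenyl)-4H-chromen-4-one F4. Alkylation with 20 and one equivalent of K2CO3 would give 5-hydroxy-3-(2,4-dihydroxyphenyl)-7-[(3-methylbut-2-en-1-yl)oxy]-4H-chromen-4-one F5, and the Eu(fod)3-catalysed Claisen rearrangement returns at 24. The cost is an unprotected ring B during alkylation, which then rests on acidity alone.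

**Step 4.** The amide base or the enolate may add to C2 of the pyranone instead of giving clean enolisation and C-acylation, and the ring may open during the aqueous amine stage. The fallback sets out from 4: Knoevenagel–Doebner condensation with malonic acid in pyridine would give (E)-3-[5,7-bis(benzyloxy)-4-oxo-4H-chromen-3-yl]prop-2-enoic acid F6, and oxalyl chloride would give (E)-3-[5,7-bis(benzyloxy)-4-oxo-4H-chromen-3-yl]prop-2-enoyl chloride F7. Acylation of excess diazomethane at 0 °C with short contact, to limit dipolar addition to the alkenes, returns at 8.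

**Step 9.** The allyl group may migrate partly to C6, because the hydrogen bond between the 5-hydroxyl and the carbonyl favours the opposite bond fixation in ring A. The product may also cyclise through its 7-hydroxyl onto the alkene. The fallback removes the chelate. It sets out from 21: acetylation (Ac2O, pyridine, 4-dimethylaminopyridine) would give 3-[2-acetoxy-4-(triisopropylsilyloxy)phenyl]-7-[(3-methylbut-2-en-1-yl)oxy]-4-oxo-4H-chromen-5-yl acetate F8. Its rearrangement, now governed by the pyranone alone, should give 3-[2-acetoxy-4-(triisopropylsilyloxy)phenyl]-7-hydroxy-8-(2-methylbut-3-en-2-yl)-4-oxo-4H-chromen-5-yl acetate F9, and ammonolysis of the acetates (NH3, MeOH, 0 °C) returns at 23.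

**Step 8.** Alkylation may also occur at the 2'-oxygen, or twice, if the acidity gap is not large enough under heterogeneous base. The fallback masks that oxygen. It sets out from 18: silylation (t-BuMe2SiCl, imidazole, DMF) would give 5,7-bis(benzyloxy)-3-[2-(tert-butyldimethylsilyloxy)-4-(triisopropylsilyloxy)phenyl]-4H-chromen-4-one F10, and hydrogenolysis would give 3-[2-(tert-butyldimethylsilyloxy)-4-(triisopropylsilyloxy)phenyl]-5,7-dihydroxy-4H-chromen-4-one F11. Alkylation with 20 would give 3-[2-(tert-butyldimethylsilyloxy)-4-(triisopropylsilyloxy)phenyl]-5-hydroxy-7-[(3-methylbut-2-en-1-yl)oxy]-4H-chromen-4-one F12, and the Claisen rearrangement would give 3-[2-(tert-butyldimethylsilyloxy)-4-(triisopropylsilyloxy)phenyl]-5,7-dihydroxy-8-(2-methylbut-3-en-2-yl)-4H-chromen-4-one F13. Bu4NF removes both silyl groups and returns at 24.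

## Further compounds

F1 | step 6 | (E)-4-[5,7-bis(benzyloxy)-4-oxo-4H-chromen-3-yl]but-3-enoic acid | OC(=O)C/C=C/c1coc2cc(OCc3ccccc3)cc(OCc3ccccc3)c2c1=O
F2 | step 6 | (E)-4-[5,7-bis(benzyloxy)-4-oxo-4H-chromen-3-yl]but-3-enoyl chloride | ClC(=O)C/C=C/c1coc2cc(OCc3ccccc3)cc(OCc3ccccc3)c2c1=O
F3 | step 5 | 5,7-bis(benzyloxy)-3-(4-ethoxy-2-hydroxyphenyl)-4H-chromen-4-one | CCOc1ccc(-c2coc3cc(OCc4ccccc4)cc(OCc4ccccc4)c3c2=O)c(O)c1
F4 | step 5 | 5,7-dihydroxy-3-(2,4-dihydroxyphenyl)-4H-chromen-4-one | O=c1c(-c2ccc(O)cc2O)coc2cc(O)cc(O)c12
F5 | step 5 | 5-hydroxy-3-(2,4-dihydroxyphenyl)-7-[(3-methylbut-2-en-1-yl)oxy]-4H-chromen-4-one | CC(C)=CCOc1cc(O)c2c(=O)c(-c3ccc(O)cc3O)coc2c1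
F6 | step 4 | (E)-3-[5,7-bis(benzyloxy)-4-oxo-4H-chromen-3-yl]prop-2-enoic acid | OC(=O)/C=C/c1coc2cc(OCc3ccccc3)cc(OCc3ccccc3)c2c1=O
F7 | step 4 | (E)-3-[5,7-bis(benzyloxy)-4-oxo-4H-chromen-3-yl]prop-2-enoyl chloride | ClC(=O)/C=C/c1coc2cc(OCc3ccccc3)cc(OCc3ccccc3)c2c1=O
F8 | step 9 | 3-[2-acetoxy-4-(triisopropylsilyloxy)phenyl]-7-[(3-methylbut-2-en-1-yl)oxy]-4-oxo-4H-chromen-5-yl acetate | CC(=O)Oc1cc(OCC=C(C)C)cc2occ(-c3ccc(O[Si](C(C)C)(C(C)C)C(C)C)cc3OC(C)=O)c(=O)c12
F9 | step 9 | 3-[2-acetoxy-4-(triisopropylsilyloxy)phenyl]-7-hydroxy-8-(2-methylbut-3-en-2-yl)-4-oxo-4H-chromen-5-yl acetate | CC(=O)Oc1cc(O)c(C(C)(C)C=C)c2occ(-c3ccc(O[Si](C(C)C)(C(C)C)C(C)C)cc3OC(C)=O)c(=O)c12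
F10 | step 8 | 5,7-bis(benzyloxy)-3-[2-(tert-butyldimethylsilyloxy)-4-(triisopropylsilyloxy)phenyl]-4H-chromen-4-one | CC(C)[Si](Oc1ccc(-c2coc3cc(OCc4ccccc4)cc(OCc4ccccc4)c3c2=O)c(O[Si](C)(C)C(C)(C)C)c1)(C(C)C)C(C)C
F11 | step 8 | 3-[2-(tert-butyldimethylsilyloxy)-4-(triisopropylsilyloxy)phenyl]-5,7-dihydroxy-4H-chromen-4-one | CC(C)[Si](Oc1ccc(-c2coc3cc(O)cc(O)c3c2=O)c(O[Si](C)(C)C(C)(C)C)c1)(C(C)C)C(C)C
F12 | step 8 | 3-[2-(tert-butyldimethylsilyloxy)-4-(triisopropylsilyloxy)phenyl]-5-hydroxy-7-[(3-methylbut-2-en-1-yl)oxy]-4H-chromen-4-one | CC(C)=CCOc1cc(O)c2c(=O)c(-c3ccc(O[Si](C(C)C)(C(C)C)C(C)C)cc3O[Si](C)(C)C(C)(C)C)coc2c1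
F13 | step 8 | 3-[2-(tert-butyldimethylsilyloxy)-4-(triisopropylsilyloxy)phenyl]-5,7-dihydroxy-8-(2-methylbut-3-en-2-yl)-4H-chromen-4-one | C=CC(C)(C)c1c(O)cc(O)c2c(=O)c(-c3ccc(O[Si](C(C)C)(C(C)C)C(C)C)cc3O[Si](C)(C)C(C)(C)C)coc12
A1 | alternative 1 | 5,7-difluoro-3-[2,4-bis(methoxymethoxy)phenyl]-4H-chromen-4-one | COCOc1ccc(-c2coc3cc(F)cc(F)c3c2=O)c(OCOC)c1
A2 | alternative 1 | 2-[2,4-bis(methoxymethoxy)phenyl]-3-hydroxy-1-(2,4,6-trifluorophenyl)prop-2-en-1-one (enol, geometry not fixed) | COCOc1ccc(C(=CO)C(=O)c2c(F)cc(F)cc2F)c(OCOC)c1
A3 | alternative 2 | 5,7-bis(benzyloxy)-3-[2,4-bis(tert-butyldimethylsilyloxy)phenyl]-4H-chromen-4-one | O=c1c(-c2ccc(O[Si](C)(C)C(C)(C)C)cc2O[Si](C)(C)C(C)(C)C)coc2cc(OCc3ccccc3)cc(OCc3ccccc3)c12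
A4 | alternative 2 | 3,5-bis(benzyloxy)-2-{2-[2,4-bis(tert-butyldimethylsilyloxy)phenyl]-2-(triphenyl-λ5-phosphanylidene)acetyl}phenyl formate | O=COc1cc(OCc2ccccc2)cc(OCc2ccccc2)c1C(=O)C(=P(c1ccccc1)(c1ccccc1)c1ccccc1)c1ccc(O[Si](C)(C)C(C)(C)C)cc1O[Si](C)(C)C(C)(C)C
A5 | alternative 3 | 5-hydroxy-7-(triisopropylsilyloxy)-8-(2-methylbut-3-en-2-yl)-3-[2,4-bis(tert-butyldimethylsilyloxy)phenyl]-4H-chromen-4-one | C=CC(C)(C)c1c(O[Si](C(C)C)(C(C)C)C(C)C)cc(O)c2c(=O)c(-c3ccc(O[Si](C)(C)C(C)(C)C)cc3O[Si](C)(C)C(C)(C)C)coc12
A6 | alternative 3 | 2-(2-diazo-3,3-dimethylpent-4-enoyl)-5-[2,4-bis(tert-butyldimethylsilyloxy)phenyl]-4H-pyran-4-one | C=CC(C)(C)C(=[N+]=[N-])C(=O)c1cc(=O)c(-c2ccc(O[Si](C)(C)C(C)(C)C)cc2O[Si](C)(C)C(C)(C)C)co1
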